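The readings are calculated for substances that don't exist, and the scatter is random.

Product stands below the substrate consumed in both earlier runs: at 5.00 h the zeta run shows 2.1% as product against 16.0% of its charge consumed, and the delta run shows 1.7% against 12.5%. So I call whatever is neither substrate nor product the pool, and I ask how fast it empties into product.

in all of them: gas 20 mM (held)

| charge | substrate | remark | time |
|---|---|---|---|
| zeta | 0.058 M | run made earlier |  |
| delta | 0.13 M | run made earlier |  |
| flask | 0.086 M |  | 8.0 h |

- zeta (time / h: product / %, substrate / %): 1.00: 0, 98.6; 2.00: 0.6, 94.7; 3.00: 0.8, 91.3; 4.00: 1.6, 87.6; 5.00: 2.1, 84.0; 6.00: 4.4, 79.8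
- delta (time / h: product / %, substrate / %): 1.00: 0, 98.9; 2.00: 0, 96.3; 3.00: 0.8, 93.0; 4.00: 1.5, 90.0; 5.00: 1.7, 87.5; 6.00: 2.0, 84.9

(scatter of a reading: 0.3 percentage points)

- at the start none of the gas is in solution
- a reading of substrate is of its free form alone

* amount of product in percent of the substrate charged, at 25 min, 2.0 h and 8.0 h

Summing the pool, as a fraction of the charge, over time up to 5.00 h gives 0.318 h in the zeta run and 0.249 h in the delta run. Product divided by that sum, both runs pooled, is 0.0671 /h: the hand-over constant, the fraction of the pool becoming product each hour, a pseudo-first-order constant as read from the readings.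

I freeze two things. The pool grows on a straight line, and the hand-over stays constant. The lines from 2.00 h to 5.00 h rise by 0.0307 /h in zeta and 0.0237 /h in delta, and they start after a lag of about 0.452 h, while gas enters. Between the charges, the flask's pool rises by 0.0279 /h. Product then grows with the square of the time past the lag, which gives nothing at 25 min, 0.224% at 2.0 h and 5.33% at 8.0 h.

A second way skips the pool: I scale the product readings at 6.00 h, interpolated between the charges, by the same square. That gives 6.42%, so the two ways part. The hand-over constant finds the cheat: on the zeta pool it predicts 3.13% at 6.00 h, and the reading of 4.4% stands 1.3 percentage points higher, against a scatter of 0.3 points. I keep the first way.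

The forecast reasons that "Product behaves as a second step fed by this pool" and gives 0%, 0.2% and 5.3%.

The flask gives <0.001%, 0.175% and 5.56%, and the forecast held.

    gas ⇌ partner, rate k1*(csat - [partner]) (kL = 0.405 /h)
    substrate + partner → intermediate A (k = 1.91 /M/h)
    substrate + partner ⇌ intermediate B (K = 23.0 /M, k = 2.84 /M/h)
    partner + intermediate A → product (k = 19.3 /M/h)

At 8.00 h in the flask, partner is made 1.06 times as fast as it is used, and the rate constant of the last step, multiplied by partner and by the share of intermediate A among intermediates A and B, is 0.0747 /h, beside my hand-over constant of 0.0671 /h. At 80.0 h in the same flask, that figure is 0.0611 /h, with product at 79.6%.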